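The earlier runs and the new flask are simulated with constants of no real substance.

1. I started from a leftover. At 0.104 d the cedar run still held 59.2% of its substrate, and target stood at 6.7%. Taking the rest of what had gone as side product, I read odds of 0.196; the first maple reading gave 0.315.

in all of them: substrate 20 mM

| flask | reagent | remark | time |
|---|---|---|---|
| cedar | 2.5 equiv | run made earlier |  |
| maple | 3.8 equiv | run made earlier |  |
| flask | 5.00 equiv |  | 5.0 d |

- cedar (time / d: target / %, substrate / %): 0.104: 6.7, 59.2; 0.208: 10.2, 35.5; 0.333: 13.4, 19.0; 0.625: 13.3, 4.7; 1.04: 12.1, 0.4; 1.67: 11.2, 0; 3.00: 9.2, 0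
- maple (time / d: target / %, substrate / %): 0.104: 10.6, 55.7; 0.208: 15.3, 31.9; 0.333: 17.6, 15.7; 0.625: 18.6, 3.3; 1.04: 16.1, 0.7; 1.67: 13.7, 0.1; 3.00: 11.1, 0.2

(readings scatter by 0.5 percentage points)

- the analysis behind the earlier runs scatters by 0.5 percentage points, standard deviation
- on the list of suspects stand: reagent + target -> over-reaction product; substrate + reagent -> target; substrate -> side product; target <-> isomer of the product

- time up to 5.0 d at which target stands highest
- the amount of target, in percent of the substrate charged, at that time
- earliest time at which at least nineteen twentieths of that best amount are there, in d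
- latest time at which they still are, in d

2. Divided by the equivalents and averaged, these readings gave 0.0807, the odds per equivalent, a selectivity factor. For the flask that made odds of 0.403, a target share of 28.7%.

3. Logarithms gave the clock. The cedar substrate fell at 4.99 /d, so I reckoned 5.85 /d for the flask. I therefore drew target's first slope at 1.68 /d, as a fraction of the charge.

4. On that clock I reckoned one decade of the flask's substrate in 0.393 d, and I put the knee there.

5. The highest maple reading was 0.777 of that run's share, which put the flask's peak near 22.3%. Beyond it the maple curve was still sinking at its last reading, 11.1%, so I drew no level.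

The forecast's way was “Summing the exponentials”, and it gave 23.1% at 0.42 d, above my peak, with the window from 0.28 d to 0.64 d.

The flask gave 22.7% at 0.444 d, with the window from 0.291 d to 0.683 d.

    reagent + target → over-reaction product (k = 3.47 × 10⁻⁵ /M/s)
    substrate + reagent → target (k = 2.07 × 10⁻⁴ /M/s)
    substrate → side product (k = 4.84 × 10⁻⁵ /s)
    target ⇌ isomer of the product (K = 0.355, k = 4.21 × 10⁻⁶ /s)

At that peak the flask held 2.18% of over-reaction product. With the reagent at 94.1% of its charge at that peak and the substrate at 0% by 5.00 d, the odds per equivalent, held constant, put side product at 71.3%, and the flask held 70.7%. For the neighbour charged with 20.0 equiv I reckoned odds of 1.61, which put its side product at 38.3%, and at 5.00 d it held 37.3%.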